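## Retrosynthetic overview

1. Target 23 ⇒ isobutyrylphloroglucinol 21 + 2 × isobutylidene-syncarpic acid 12, joined by two catalyst-controlled Friedel–Crafts-type Michael additions that form both benzylic C–C bonds and both stereocentres.
2. 12 ⇒ syncarpic acid 9 + isobutyraldehyde 10 (Knoevenagel via the Mannich base).
3. 9 ⇒ two-carbon ring expansion (4 → 6) of tetramethylcyclobutane-1,3-dione 3 with ethoxyacetylide; 3 ⇒ isobutyryl chloride 1 (ketene dimerisation).
4. 21 ⇒ Mg-templated Claisen cyclisation of a C10 triketo acid 18 ⇐ acetylacetone 13 + methyl isobutyrate 14 + CO2.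
5. Ring order: cyclobutanedione, then its expansion to the syncarpic six-membered ring (made once, used twice); the aromatic ring by Claisen cyclisation; no ring is formed in the final union.

Assumption: the two identically written [C@H] centres mean the C2-symmetric (R,R) isomer (not the meso form), and the quinine-derived catalyst of step 7 is taken to deliver the aryl group to the Si face of 12 (which gives R); if the first run shows the opposite sense, its quinidine-derived pseudo-enantiomer is used.

## Route

Step 1
Reactants: 1 isobutyryl chloride (2 equiv)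
Product: 3 2,2,4,4-tetramethylcyclobutane-1,3-dione, via dimethylketene 2 (not isolated)
Conditions: Et3N (1.05 equiv), Et2O, reflux, 24 h; filter, crystallise
Reagents that add atoms: none
Why: Dehydrochlorination gives dimethylketene, which dimerises head-to-tail (ketene [2+2] dimerisation) to the cyclobutane-1,3-dione; no stereocentre.

Step 2
Reactants: 3 2,2,4,4-tetramethylcyclobutane-1,3-dione; 4 ethoxyacetylene
Product: 9 syncarpic acid (2,2,4,4-tetramethylcyclohexane-1,3,5-trione), via lithium ethoxyacetylide 5 (not isolated), via lithium cyclobutanolate adduct 6 (not isolated), via ring-opened ynone enolate 7 (not isolated), via ethyl enol ether 8 (not isolated)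
Conditions: 4 (1.1 equiv), n-BuLi (1.05 equiv), THF, −78 °C; add 3, −78 → 23 °C; t-BuOH (1 equiv), 40 °C (0.05 M); then 2 M aq. HCl, 50 °C
Reagents that add atoms: water, O
Why: Proposed new method: the alkynyllithium adds to one strained C=O, the cyclobutanolate opens by strain-driven retro-aldol C–C scission to a lithium enolate (as in the known Grignard ring cleavage of this dione to β-diketones), Li chelation between the enolate oxygen and the ynone C=O holds the enolate carbon rather than oxygen over the alkyne so that a 6-endo-dig carba-Michael addition at the ethoxy-bearing carbon closes the six-membered ring (vinyl anion protonated by t-BuOH), and acid hydrolysis of the vinylogous ester gives the trione, i.e. a net insertion of C2 into the four-membered ring with ethoxyacetylide serving as an acetate-enolate equivalent that has no acidic C–H to quench the enolate; the closest known reaction types are the alkoxide-induced dimer-to-trimer ring expansion of dimethylketene dimer and 6-endo-dig conjugate cyclisations onto ynones (chromone synthesis); no stereocentre.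

Step 3
Reactants: 9 syncarpic acid; 10 isobutyraldehyde
Product: 12 4,4,6,6-tetramethyl-2-(2-methylpropylidene)cyclohexane-1,3,5-trione, via Mannich base 11 (not isolated)
Conditions: piperidine (1.0 equiv), 10 (1.1 equiv), CH2Cl2, 0 → 23 °C; then 1 M aq. HCl wash, 23 °C; use promptly
Reagents that add atoms: none
Why: Knoevenagel condensation run through the Mannich base, in which the stoichiometric amine traps the very electrophilic alkylidene and so prevents addition of a second syncarpic acid, and acid then eliminates piperidine to the alkene, which has no E/Z isomers because the trione ring is symmetric.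

Step 4
Reactants: 13 pentane-2,4-dione (acetylacetone); 14 methyl isobutyrate
Product: 16 7-methyloctane-2,4,6-trione, via dilithio acetylacetone 15 (not isolated)
Conditions: 13 (2 equiv), LDA (4 equiv), THF, 0 °C; then 14 (1 equiv), 0 → 23 °C; 1 M HCl
Reagents that add atoms: none
Why: Claisen-type acylation of the 1,3-dianion of a β-diketone at its terminal carbon (Hauser–Harris triketone synthesis), with the second equivalent of dianion absorbing the acidic product.

Step 5
Reactants: 16 7-methyloctane-2,4,6-trione
Product: 18 8-methyl-3,5,7-trioxononanoic acid, via trilithio triketone 17 (not isolated)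
Conditions: LDA (3.3 equiv), THF, 0 °C; CO2 (g), −78 → 0 °C; cold 1 M HCl; use at once
Reagents that add atoms: carbon dioxide, O=C=O
Why: The third deprotonation takes place at the unhindered terminal CH3 rather than the isopropyl CH, and this terminal carbanion is the most nucleophilic site of the trianion, so CO2 is taken up there (Harris carboxylation of polyketone polyanions).

Step 6
Reactants: 18 8-methyl-3,5,7-trioxononanoic acid
Product: 21 isobutyrylphloroglucinol (2-methyl-1-(2,4,6-trihydroxyphenyl)propan-1-one), via pyrone 19 (not isolated), via triketo methyl ester 20 (not isolated)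
Conditions: Ac2O, 23 °C; evaporate; Mg(OMe)2 (4 equiv), MeOH, reflux, N2; 2 M HCl
Reagents that add atoms: none
Why: Enol lactonisation activates the carboxyl group as the 4-hydroxy-2-pyrone, methoxide reopens it to the triketo ester held as a magnesium chelate, and Mg-templated intramolecular Claisen (Dieckmann-type) condensation of C6 onto the ester followed by enolisation gives the aromatic ring (biomimetic polyketide cyclisation), the aldol alternative being disfavoured by the hindered isopropyl ketone.

Step 7
Reactants: 21 isobutyrylphloroglucinol; 12 4,4,6,6-tetramethyl-2-(2-methylpropylidene)cyclohexane-1,3,5-trione (2.2 equiv)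
Product: 23 (R,R)-myrtucommulone A, via mono-adduct 22 (not isolated)
Conditions: quinine-derived squaramide (9-amino-9-deoxy-epi-quinine 3,5-bis(trifluoromethyl)phenyl squaramide, 20 mol %), 4 Å MS, CH2Cl2/Et2O 5:1, −30 °C, 48 h; aq. citric acid; prep. HPLC
Reagents that add atoms: none
Why: Two successive Friedel–Crafts-type Michael additions of ring carbons C3 and C5 of the acylphloroglucinol to the alkylidene trione under bifunctional tertiary-amine/hydrogen-bond-donor catalysis (asymmetric Friedel–Crafts–Michael addition, a reaction class used for acylphloroglucinols and alkylidene 1,3-diones), in which the catalyst delivers the aryl carbon to the Si face of the alkylidene carbon each time and so sets both benzylic centres as R, the (R,R) isomer being enriched over (S,S) by Horeau amplification and the meso isomer removed by HPLC.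

## Compound list

1 | isobutyryl chloride (2-methylpropanoyl chloride) | CC(C)C(Cl)=O | starting material
2 | dimethylketene | CC(C)=C=O | intermediate
3 | 2,2,4,4-tetramethylcyclobutane-1,3-dione | CC1(C)C(=O)C(C)(C)C1=O | intermediate
4 | ethoxyacetylene (ethoxyethyne) | C#COCC | starting material
5 | lithium ethoxyacetylide | [Li]C#COCC | intermediate
6 | lithium 1-(ethoxyethynyl)-2,2,4,4-tetramethyl-3-oxocyclobutan-1-olate | [Li+].[O-]C1(C#COCC)C(C)(C)C(=O)C1(C)C | intermediate
7 | lithium 7-ethoxy-2,4,4-trimethyl-5-oxohept-2-en-6-yn-3-olate | [Li+].CC(C)=C([O-])C(C)(C)C(=O)C#COCC | intermediate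
8 | 3-ethoxy-4,4,6,6-tetramethylcyclohex-2-ene-1,5-dione | CCOC1=CC(=O)C(C)(C)C(=O)C1(C)C | intermediate
9 | syncarpic acid (2,2,4,4-tetramethylcyclohexane-1,3,5-trione) | CC1(C)C(=O)CC(=O)C(C)(C)C1=O | intermediate
10 | isobutyraldehyde (2-methylpropanal) | CC(C)C=O | starting material
11 | 3-hydroxy-4,4,6,6-tetramethyl-2-[2-methyl-1-(piperidin-1-yl)propyl]cyclohex-2-ene-1,5-dione (racemic Mannich base) | CC(C)C(N1CCCCC1)C1=C(O)C(C)(C)C(=O)C(C)(C)C1=O | intermediate
12 | 4,4,6,6-tetramethyl-2-(2-methylpropylidene)cyclohexane-1,3,5-trione | CC(C)C=C1C(=O)C(C)(C)C(=O)C(C)(C)C1=O | intermediate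
13 | pentane-2,4-dione (acetylacetone) | CC(=O)CC(C)=O | starting material
14 | methyl isobutyrate (methyl 2-methylpropanoate) | COC(=O)C(C)C | starting material
15 | dilithium salt of the pentane-2,4-dione 1,3-dianion | [Li+].[Li+].C=C([O-])C=C(C)[O-] | intermediate
16 | 7-methyloctane-2,4,6-trione | CC(=O)CC(=O)CC(=O)C(C)C | intermediate
17 | trilithium salt of the 7-methyloctane-2,4,6-trione 1,3,5-trianion | [Li+].[Li+].[Li+].C=C([O-])C=C([O-])C=C([O-])C(C)C | intermediate
18 | 8-methyl-3,5,7-trioxononanoic acid | OC(=O)CC(=O)CC(=O)CC(=O)C(C)C | intermediate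
19 | 4-hydroxy-6-(3-methyl-2-oxobutyl)-2H-pyran-2-one | CC(C)C(=O)CC1=CC(O)=CC(=O)O1 | intermediate
20 | methyl 8-methyl-3,5,7-trioxononanoate | COC(=O)CC(=O)CC(=O)CC(=O)C(C)C | intermediate
21 | isobutyrylphloroglucinol (2-methyl-1-(2,4,6-trihydroxyphenyl)propan-1-one) | CC(C)C(=O)c1c(O)cc(O)cc1O | intermediate
22 | 3-hydroxy-4,4,6,6-tetramethyl-2-{(1R)-2-methyl-1-[2,4,6-trihydroxy-3-(2-methylpropanoyl)phenyl]propyl}cyclohex-2-ene-1,5-dione | CC(C)C(=O)c1c(O)cc(O)c([C@H](C2=C(O)C(C)(C)C(=O)C(C)(C)C2=O)C(C)C)c1O | intermediate
23 | (R,R)-myrtucommulone A, 2,2'-{[2,4,6-trihydroxy-5-(2-methylpropanoyl)-1,3-phenylene]bis[(1R)-2-methylpropane-1,1-diyl]}bis(3-hydroxy-4,4,6,6-tetramethylcyclohex-2-ene-1,5-dione) | CC(C)C(=O)c1c(O)c([C@H](C2=C(O)C(C)(C)C(=O)C(C)(C)C2=O)C(C)C)c(O)c([C@H](C2=C(O)C(C)(C)C(=O)C(C)(C)C2=O)C(C)C)c1O | target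

## Summary and fallbacks

Total step count: 7. Longest linear sequence: 4 steps (1 → 3 → 9 → 12 → 23; the branch 13 → 16 → 18 → 21 → 23 is equally long).

Three steps most likely to fail:

**Step 2 (the proposed new ring expansion).** Risks are incomplete ring opening of 6 and O- instead of C-cyclisation of enolate 7. The fallback uses known chemistry, sets out from 21 and comes back at 9. Compound 21 is exhaustively C-methylated (MeI, NaOMe, MeOH, reflux) to 2-isobutyryl-4,4,6,6-tetramethylcyclohexane-1,3,5-trione F1. The acyl group of F1 is then removed by retro-Claisen cleavage in refluxing 6 M HCl to give 9. This replaces the ring expansion by dearomatising alkylation of a phloroglucinol and makes the supply of 9 linear from 13.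

**Step 5 (trianion carboxylation).** Risks are incomplete third deprotonation and loss of the labile β-keto acid 18 by decarboxylation or aldol cyclisation. The fallback sets out from 14 and comes back at 19. Methyl acetoacetate is self-condensed (cat. NaHCO3, 170 °C, MeOH distilled off) to dehydroacetic acid F2. F2 is deacetylated in 90% H2SO4 at 130 °C to triacetic acid lactone F3. The dianion of F3 (NaNH2, liq. NH3) is acylated at its 6-methyl group by 14 to give 19, which continues with the Mg(OMe)2 stage of step 6. The lactone carbonyl is thus in place from the start and no free triketo acid is handled.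

**Step 7 (enantio- and diastereocontrol).** Risks are a racemic background reaction and slow catalyst turnover caused by the acidic enol of the product. The fallback sets out from 12 and 21 and comes back at 23. The two Michael additions are run without chiral control (Et3N, THF, 23 °C, the racemic coupling). This gives 23 together with meso-myrtucommulone A F4 and (S,S)-myrtucommulone A F5. Compound 23 is isolated by preparative HPLC on a chiral stationary phase (amylose tris(3,5-dimethylphenylcarbamate)). Stereocontrol is replaced by resolution, at the cost of most of the material.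

Further compounds
F1 | step 2 | 2-isobutyryl-4,4,6,6-tetramethylcyclohexane-1,3,5-trione (enol form) | CC(C)C(=O)C1=C(O)C(C)(C)C(=O)C(C)(C)C1=O
F2 | step 5 | dehydroacetic acid (3-acetyl-4-hydroxy-6-methyl-2H-pyran-2-one) | CC(=O)C1=C(O)C=C(C)OC1=O
F3 | step 5 | triacetic acid lactone (4-hydroxy-6-methyl-2H-pyran-2-one) | CC1=CC(O)=CC(=O)O1
F4 | step 7 | meso-myrtucommulone A (R,S) | CC(C)C(=O)c1c(O)c([C@H](C2=C(O)C(C)(C)C(=O)C(C)(C)C2=O)C(C)C)c(O)c([C@@H](C2=C(O)C(C)(C)C(=O)C(C)(C)C2=O)C(C)C)c1O
F5 | step 7 | (S,S)-myrtucommulone A | CC(C)C(=O)c1c(O)c([C@@H](C2=C(O)C(C)(C)C(=O)C(C)(C)C2=O)C(C)C)c(O)c([C@@H](C2=C(O)C(C)(C)C(=O)C(C)(C)C2=O)C(C)C)c1O
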